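Ring carbons are called C1 (quaternary, CH3 and side chain), C2 (CH with the 3-hydroxypropyl), C3 (alkylidene carbon), C4, C5 and C6 (C(CH3)OH). C4 is β to C6 and C3 is β to the aldehyde, so the C3–C4 bond links two acceptor carbons. A cyclopropanol standing for C6/C5/C4 is opened by palladium to a ketone homoenolate that couples within the molecule with a (Z)-enol triflate at C3: one operation closes the cyclohexane, unveils the C6 ketone and fixes the tetrasubstituted alkene. The acyclic precursor gets its C1/C2 dyad from an enantioselective Ireland–Claisen rearrangement; C6 is set by methyl addition, the side chain by B-alkyl Suzuki coupling.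

Key step: step 8

Assumption on step 2: the (R,R)-bromoborane controller is taken to give acid 6 as the (2S,3S) enantiomer; if the sense of induction is the reverse, the (S,S)-controller is used and nothing else changes.
Assumption on compound 2: it is taken as a catalogue compound (otherwise it is one step from δ-valerolactone).
TBS = tert-butyldimethylsilyl.

Step 1
Reactants: 1 (E)-3-methylpent-2-en-4-yn-1-ol; 2 5-[(tert-butyldimethylsilyl)oxy]pentanoic acid
Product: 3 (E)-3-methylpent-2-en-4-yn-1-yl 5-[(tert-butyldimethylsilyl)oxy]pentanoate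
Conditions: DCC, DMAP (cat.), CH2Cl2, 0 °C → rt
Reagents that add atoms: none
Why: Steglich esterification of a primary allylic alcohol with an unhindered acid; no stereocentre is involved.

Step 2
Reactants: 3 (E)-3-methylpent-2-en-4-yn-1-yl 5-[(tert-butyldimethylsilyl)oxy]pentanoate
Product: 6 (2S,3S)-2-{3-[(tert-butyldimethylsilyl)oxy]propyl}-3-ethynyl-3-methylpent-4-enoic acid, via boron ketene acetal 4 (not isolated), via acyloxyborane 5 (not isolated)
Conditions: (R,R)-bromoborane controller [made in the flask from (R,R)-N,N'-bis{[3,5-bis(trifluoromethyl)phenyl]sulfonyl}-1,2-diphenylethane-1,2-diamine and BBr3, CH2Cl2, volatiles removed], Et3N, toluene/hexane, −78 °C, then −20 → 4 °C; aqueous work-up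
Reagents that add atoms: none
Why: Enantioselective boron-enolate Ireland–Claisen rearrangement: these conditions should give the E(O)-enolate (alkyl chain trans to O–B), which rearranges through a chair with the ethynyl group of the (E)-alkene equatorial, so the relative configuration of quaternary C1 and tertiary C2 follows from the two geometries and the absolute sense from the C2-symmetric diazaborolidine shielding one enolate face.

Step 3
Reactants: 6 (2S,3S)-2-{3-[(tert-butyldimethylsilyl)oxy]propyl}-3-ethynyl-3-methylpent-4-enoic acid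
Product: 9 ethyl (4S,5S)-4-{3-[(tert-butyldimethylsilyl)oxy]propyl}-5-ethynyl-2,5-dimethyl-3-oxohept-6-enoate (both epimers at the ester α-carbon), via acyl imidazolide 7 (not isolated), via acylmalonate half-ester 8 (not isolated)
Conditions: CDI, THF, rt; then ethyl hydrogen methylmalonate, MgCl2, Et3N, MeCN, rt → 45 °C; aqueous citric acid
Reagents that add atoms: ethyl hydrogen methylmalonate (3-ethoxy-2-methyl-3-oxopropanoic acid), CCOC(=O)C(C)C(=O)O
Why: Acyl imidazolide formation and decarboxylative Claisen-type C-acylation of the magnesium enolate of the malonate half-ester under near-neutral conditions, which should leave the stereocentre α to the acyl group untouched; the new α-methyl centre forms as a mixture that step 4 removes.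

Step 4
Reactants: 9 ethyl (4S,5S)-4-{3-[(tert-butyldimethylsilyl)oxy]propyl}-5-ethynyl-2,5-dimethyl-3-oxohept-6-enoate
Product: 11 ethyl (2Z,4S,5S)-4-{3-[(tert-butyldimethylsilyl)oxy]propyl}-5-ethynyl-2,5-dimethyl-3-{[(trifluoromethyl)sulfonyl]oxy}hepta-2,6-dienoate, via sodium enolate 10 (not isolated)
Conditions: NaH (1.05 equiv), CH2Cl2, 0 °C; then Tf2O, −78 → 0 °C
Reagents that add atoms: trifluoromethanesulfonic anhydride, O=S(=O)(OS(=O)(=O)C(F)(F)F)C(F)(F)F
Why: O-triflation of the sodium-chelated β-keto ester enolate, in which the metal holds the enolate oxygen and the ester carbonyl cis, should give the (Z)-enol triflate (TfO cis to CO2Et, CH3 cis to C2) and erases the epimeric centre.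

Step 5
Reactants: 11 the (Z)-enol triflate with the ethynyl group
Product: 12 ethyl (2Z,4S,5S)-5-acetyl-4-{3-[(tert-butyldimethylsilyl)oxy]propyl}-2,5-dimethyl-3-{[(trifluoromethyl)sulfonyl]oxy}hepta-2,6-dienoate
Conditions: Ph3PAuCl (5 mol %), AgOTf (5 mol %), H2O (3 equiv), 1,4-dioxane, 60 °C
Reagents that add atoms: water, O
Why: Markovnikov hydration of the terminal alkyne by π-activation with univalent gold gives the methyl ketone; it is placed after step 4 because the enol triflate, unlike the β-keto ester, cannot attack the activated alkyne.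

Step 6
Reactants: 12 the methyl ketone
Product: 13 ethyl (2Z,4S,5S)-4-{3-[(tert-butyldimethylsilyl)oxy]propyl}-2,5-dimethyl-3-{[(trifluoromethyl)sulfonyl]oxy}-5-{1-[(trimethylsilyl)oxy]ethenyl}hepta-2,6-dienoate
Conditions: TMSOTf, Et3N, CH2Cl2, 0 °C
Reagents that add atoms: trimethylsilyl trifluoromethanesulfonate, C[Si](C)(C)OS(=O)(=O)C(F)(F)F
Why: Soft enolisation and O-silylation; the ketone has α-hydrogens only on its methyl group, so a single silyl enol ether can form.

Step 7
Reactants: 13 the trimethylsilyl enol ether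
Product: 15 ethyl (2Z,4S,5S)-4-{3-[(tert-butyldimethylsilyl)oxy]propyl}-5-(1-hydroxycyclopropyl)-2,5-dimethyl-3-{[(trifluoromethyl)sulfonyl]oxy}hepta-2,6-dienoate, via silyl cyclopropyl ether 14 (not isolated)
Conditions: Et2Zn, CH2I2, CH2Cl2, 0 °C → rt; then citric acid, MeOH, 0 °C
Reagents that add atoms: diiodomethane, ICI
Why: Simmons–Smith cyclopropanation (Et2Zn/CH2I2 variant) is fastest at the electron-rich silyl enol ether and far slower at the hindered vinyl group and the electron-poor enol triflate; mild acidic methanolysis then frees the cyclopropanol while the primary TBS ether stays.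

Step 8
Reactants: 15 the cyclopropanol enol triflate
Product: 17 ethyl (2E)-2-[(2R,3S)-2-{3-[(tert-butyldimethylsilyl)oxy]propyl}-3-ethenyl-3-methyl-4-oxocyclohexylidene]propanoate, via seven-membered palladacycle 16 (not isolated)
Conditions: Pd(OAc)2 (10 mol %), XPhos (20 mol %), Cs2CO3 (2 equiv), toluene, 80 °C
Reagents that add atoms: none
Why: Zerovalent palladium inserts into the C3–OTf bond with retention of the (Z) geometry, the caesium cyclopropanolate binds the metal, and strain-driven β-carbon elimination opens the cyclopropane (its two CH2 groups are equivalent) to the β-keto alkylpalladium, so that C3 and C4 sit on one metal in palladacycle 16, from which C(sp3)–C(sp2) reductive elimination forms C3–C4. The closest known reaction type is the palladium-catalysed ring-opening cross-coupling of cyclopropanols (ketone homoenolates) with aryl and alkenyl halides or triflates, run here within one molecule. The six-membered ring closes by reductive elimination from a seven-membered palladacycle, not by attack on a π bond, so no exo/endo choice arises. No stereocentre is created: C1 and C2 are untouched and the tetrasubstituted alkene keeps the geometry set in step 4 (ester cis to the new C4, CH3 cis to C2). The step needs C–C reductive elimination to outrun β-hydride elimination at C5 and O-vinylation by the alkoxide; the bulky biaryl phosphine and the closeness of the two carbon ligands in the chelate are expected to secure this. It joins two carbons that are both acceptor positions (β to the C6 ketone and β to the ester), the polarity of C4 being reversed by the cyclopropanol.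

Step 9
Reactants: 17 the cyclohexanone
Product: 18 ethyl (2E)-2-[(2R,3S,4S)-2-{3-[(tert-butyldimethylsilyl)oxy]propyl}-3-ethenyl-4-hydroxy-3,4-dimethylcyclohexylidene]propanoate
Conditions: CeCl3 (anhydrous), MeMgBr, THF, −78 → 0 °C
Reagents that add atoms: methylmagnesium bromide, C[Mg]Br
Why: 1,2-Addition of the weakly basic methylcerium reagent to the ketone in preference to the hindered conjugated ester; the C2 chain is held axial by allylic 1,3-strain with the alkylidene CH3, so attack is expected on the ring face anti to that chain and to the C1 methyl, which places the C6 hydroxyl cis to both (4S).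

Step 10
Reactants: 19 geranyl chloride [(E)-1-chloro-3,7-dimethylocta-2,6-diene]; 20 but-2-ynal
Product: 22 (6E)-7,11-dimethyldodeca-6,10-dien-2-yn-4-ol (racemic), via geranylbarium chloride 21 (not isolated)
Conditions: BaI2, lithium biphenylide, THF, rt; then 19, −78 °C; then 20, −78 °C
Reagents that add atoms: none
Why: α-Selective carbonyl allylation with an allylic barium reagent, which reacts at its unsubstituted terminus with retention of the (E) geometry; the carbinol centre forms racemic and is reset in steps 11 and 12.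

Step 11
Reactants: 22 the racemic propargylic alcohol
Product: 23 (6E)-7,11-dimethyldodeca-6,10-dien-2-yn-4-one
Conditions: MnO2, CH2Cl2, rt
Reagents that add atoms: none
Why: Oxidation of a propargylic alcohol with MnO2 under neutral conditions, which should keep the β,γ-double bond out of conjugation.

Step 12
Reactants: 23 the ynone
Product: 24 (4R,6E)-7,11-dimethyldodeca-6,10-dien-2-yn-4-ol
Conditions: Ru[(R,R)-TsDPEN](p-cymene) (2 mol %), i-PrOH, rt, no added base
Reagents that add atoms: none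
Why: Asymmetric transfer hydrogenation of an alkynyl ketone, in which the alkynyl group takes the place that an aryl group holds with this catalyst family, so the (R,R)-catalyst should give the (R)-alcohol; base is left out to spare the skipped enone.

Step 13
Reactants: 24 the (R)-propargylic alcohol
Product: 25 tert-butyl{[(4R,6E)-7,11-dimethyldodeca-6,10-dien-2-yn-4-yl]oxy}dimethylsilane
Conditions: TBSCl, imidazole, DMF, rt
Reagents that add atoms: tert-butyldimethylsilyl chloride, CC(C)(C)[Si](C)(C)Cl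
Why: Silyl ether formation; the stereocentre is not touched.

Step 14
Reactants: 25 the silyl ether
Product: 27 tert-butyl{[(2E,4R,6E)-2-iodo-7,11-dimethyldodeca-2,6,10-trien-4-yl]oxy}dimethylsilane, via alkenylzirconocene chloride 26 (not isolated)
Conditions: Cp2Zr(H)Cl (1.5 equiv), THF, rt → 40 °C; then I2, 0 °C
Reagents that add atoms: iodine, II
Why: Syn-hydrozirconation of the internal alkyne places zirconium on the less hindered methyl-bearing carbon, and iodinolysis with retention gives the (E)-vinyl iodide; the trisubstituted alkenes do not react.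

Step 15
Reactants: 18 the tertiary alcohol with the vinyl group; 27 the vinyl iodide
Product: 29 ethyl (2E)-2-[(2R,3S,4S)-2-{3-[(tert-butyldimethylsilyl)oxy]propyl}-3-{(3E,5R,7E)-5-[(tert-butyldimethylsilyl)oxy]-3,8,12-trimethyltrideca-3,7,11-trien-1-yl}-4-hydroxy-3,4-dimethylcyclohexylidene]propanoate, via B-alkyl-9-borabicyclononane 28 (not isolated)
Conditions: 9-BBN dimer (excess), THF, 50 °C; then 27, Pd(dppf)Cl2 (10 mol %), AsPh3, Cs2CO3, DMF/H2O, rt
Reagents that add atoms: none
Why: Anti-Markovnikov hydroboration of the only monosubstituted alkene and B-alkyl Suzuki–Miyaura coupling with retention of the vinyl iodide geometry build the (E)-trisubstituted side-chain alkene; the tetrasubstituted alkene, the ester and the tertiary alcohol are tolerated.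

Step 16
Reactants: 29 the coupled ester
Product: 30 (2E)-2-[(2R,3S,4S)-2-{3-[(tert-butyldimethylsilyl)oxy]propyl}-3-{(3E,5R,7E)-5-[(tert-butyldimethylsilyl)oxy]-3,8,12-trimethyltrideca-3,7,11-trien-1-yl}-4-hydroxy-3,4-dimethylcyclohexylidene]propan-1-ol
Conditions: i-Bu2AlH (4 equiv), CH2Cl2, −78 → 0 °C; Rochelle salt work-up
Reagents that add atoms: none
Why: Hydride reduction of the conjugated ester to the allylic alcohol; silyl ethers and alkenes are inert.

Step 17
Reactants: 30 the allylic alcohol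
Product: 31 (2E)-2-[(2R,3S,4S)-2-{3-[(tert-butyldimethylsilyl)oxy]propyl}-3-{(3E,5R,7E)-5-[(tert-butyldimethylsilyl)oxy]-3,8,12-trimethyltrideca-3,7,11-trien-1-yl}-4-hydroxy-3,4-dimethylcyclohexylidene]propanal
Conditions: MnO2, CH2Cl2, rt
Reagents that add atoms: none
Why: Allylic oxidation with MnO2 touches only the primary allylic alcohol (the tertiary alcohol and both silyl ethers are inert) and its neutral conditions should keep the enal geometry.

Step 18
Reactants: 31 the bis-silyl enal
Product: 32 (2E)-2-[(2R,3S,4S)-4-hydroxy-3-[(3E,5R,7E)-5-hydroxy-3,8,12-trimethyltrideca-3,7,11-trien-1-yl]-2-(3-hydroxypropyl)-3,4-dimethylcyclohexylidene]propanal (CNP0417035.1)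
Conditions: n-Bu4NF, AcOH, THF, 0 °C → rt
Reagents that add atoms: none
Why: Fluoride cleavage of the primary and the allylic secondary silyl ether, buffered with acetic acid to spare the enal.

Compound list
1 | (E)-3-methylpent-2-en-4-yn-1-ol | C#C/C(C)=C/CO | starting material
2 | 5-[(tert-butyldimethylsilyl)oxy]pentanoic acid | OC(=O)CCCCO[Si](C)(C)C(C)(C)C | starting material
3 | (E)-3-methylpent-2-en-4-yn-1-yl 5-[(tert-butyldimethylsilyl)oxy]pentanoate | C#C/C(C)=C/COC(=O)CCCCO[Si](C)(C)C(C)(C)C | intermediate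
4 | boron ketene acetal: E(O)-enolate of 3 on the (R,R)-diazaborolidine | C#C/C(C)=C/CO/C(OB1N(S(=O)(=O)c2cc(cc(c2)C(F)(F)F)C(F)(F)F)[C@H](c2ccccc2)[C@@H](c2ccccc2)N1S(=O)(=O)c1cc(cc(c1)C(F)(F)F)C(F)(F)F)=C\CCCO[Si](C)(C)C(C)(C)C | intermediate (not isolated)
5 | acyloxyborane of acid 6 | C=C[C@@](C#C)(C)[C@H](CCCO[Si](C)(C)C(C)(C)C)C(=O)OB1N(S(=O)(=O)c2cc(cc(c2)C(F)(F)F)C(F)(F)F)[C@H](c2ccccc2)[C@@H](c2ccccc2)N1S(=O)(=O)c1cc(cc(c1)C(F)(F)F)C(F)(F)F | intermediate (not isolated)
6 | (2S,3S)-2-{3-[(TBS)oxy]propyl}-3-ethynyl-3-methylpent-4-enoic acid | C=C[C@@](C#C)(C)[C@H](CCCO[Si](C)(C)C(C)(C)C)C(=O)O | intermediate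
7 | acyl imidazolide of 6 | C=C[C@@](C#C)(C)[C@H](CCCO[Si](C)(C)C(C)(C)C)C(=O)n1ccnc1 | intermediate (not isolated)
8 | acylmalonate half-ester (2-acyl-2-methylmalonic acid monoethyl ester) | C=C[C@@](C#C)(C)[C@H](CCCO[Si](C)(C)C(C)(C)C)C(=O)C(C)(C(=O)O)C(=O)OCC | intermediate (not isolated)
9 | ethyl (4S,5S)-4-{3-[(TBS)oxy]propyl}-5-ethynyl-2,5-dimethyl-3-oxohept-6-enoate, both epimers at the ester α-carbon | C=C[C@@](C#C)(C)[C@H](CCCO[Si](C)(C)C(C)(C)C)C(=O)C(C)C(=O)OCC | intermediate
10 | sodium (Z)-enolate of 9 | C=C[C@@](C#C)(C)[C@H](CCCO[Si](C)(C)C(C)(C)C)/C(=C(\C)C(=O)OCC)[O-].[Na+] | intermediate (not isolated)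
11 | ethyl (2Z,4S,5S)-4-{3-[(TBS)oxy]propyl}-5-ethynyl-2,5-dimethyl-3-{[(trifluoromethyl)sulfonyl]oxy}hepta-2,6-dienoate | C=C[C@@](C#C)(C)[C@H](CCCO[Si](C)(C)C(C)(C)C)/C(=C(\C)C(=O)OCC)OS(=O)(=O)C(F)(F)F | intermediate
12 | ethyl (2Z,4S,5S)-5-acetyl-4-{3-[(TBS)oxy]propyl}-2,5-dimethyl-3-{[(trifluoromethyl)sulfonyl]oxy}hepta-2,6-dienoate | C=C[C@@](C(C)=O)(C)[C@H](CCCO[Si](C)(C)C(C)(C)C)/C(=C(\C)C(=O)OCC)OS(=O)(=O)C(F)(F)F | intermediate
13 | ethyl (2Z,4S,5S)-4-{3-[(TBS)oxy]propyl}-2,5-dimethyl-3-{[(trifluoromethyl)sulfonyl]oxy}-5-{1-[(trimethylsilyl)oxy]ethenyl}hepta-2,6-dienoate | C=C[C@@](C(=C)O[Si](C)(C)C)(C)[C@H](CCCO[Si](C)(C)C(C)(C)C)/C(=C(\C)C(=O)OCC)OS(=O)(=O)C(F)(F)F | intermediate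
14 | trimethylsilyl ether of cyclopropanol 15 | C=C[C@@](C1(O[Si](C)(C)C)CC1)(C)[C@H](CCCO[Si](C)(C)C(C)(C)C)/C(=C(\C)C(=O)OCC)OS(=O)(=O)C(F)(F)F | intermediate (not isolated)
15 | ethyl (2Z,4S,5S)-4-{3-[(TBS)oxy]propyl}-5-(1-hydroxycyclopropyl)-2,5-dimethyl-3-{[(trifluoromethyl)sulfonyl]oxy}hepta-2,6-dienoate | C=C[C@@](C1(O)CC1)(C)[C@H](CCCO[Si](C)(C)C(C)(C)C)/C(=C(\C)C(=O)OCC)OS(=O)(=O)C(F)(F)F | intermediate
16 | seven-membered alkyl(alkenyl)palladium intermediate, phosphine ligand omitted | C=C[C@@]1(C)[C@H](CCCO[Si](C)(C)C(C)(C)C)/C(=C(\C)C(=O)OCC)[Pd]CCC1=O | intermediate (not isolated)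
17 | ethyl (2E)-2-[(2R,3S)-2-{3-[(TBS)oxy]propyl}-3-ethenyl-3-methyl-4-oxocyclohexylidene]propanoate | C=C[C@@]1(C)[C@H](CCCO[Si](C)(C)C(C)(C)C)/C(=C(\C)C(=O)OCC)CCC1=O | intermediate
18 | ethyl (2E)-2-[(2R,3S,4S)-2-{3-[(TBS)oxy]propyl}-3-ethenyl-4-hydroxy-3,4-dimethylcyclohexylidene]propanoate | C=C[C@@]1(C)[C@H](CCCO[Si](C)(C)C(C)(C)C)/C(=C(\C)C(=O)OCC)CC[C@]1(C)O | intermediate
19 | geranyl chloride, (E)-1-chloro-3,7-dimethylocta-2,6-diene | CC(C)=CCC/C(C)=C/CCl | starting material
20 | but-2-ynal | CC#CC=O | starting material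
21 | geranylbarium chloride | CC(C)=CCC/C(C)=C/C[Ba]Cl | intermediate (not isolated)
22 | (6E)-7,11-dimethyldodeca-6,10-dien-2-yn-4-ol, racemic | CC#CC(O)C/C=C(\C)CCC=C(C)C | intermediate
23 | (6E)-7,11-dimethyldodeca-6,10-dien-2-yn-4-one | CC#CC(=O)C/C=C(\C)CCC=C(C)C | intermediate
24 | (4R,6E)-7,11-dimethyldodeca-6,10-dien-2-yn-4-ol | CC#C[C@H](O)C/C=C(\C)CCC=C(C)C | intermediate
25 | tert-butyl{[(4R,6E)-7,11-dimethyldodeca-6,10-dien-2-yn-4-yl]oxy}dimethylsilane | CC#C[C@H](O[Si](C)(C)C(C)(C)C)C/C=C(\C)CCC=C(C)C | intermediate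
26 | (E)-alkenylzirconocene chloride from 25 (Zr on the methyl-bearing carbon, Cp rings drawn σ-bonded) | CC(C)=CCC/C(C)=C/C[C@@H](O[Si](C)(C)C(C)(C)C)/C=C(\C)[Zr](Cl)(C1C=CC=C1)C1C=CC=C1 | intermediate (not isolated)
27 | tert-butyl{[(2E,4R,6E)-2-iodo-7,11-dimethyldodeca-2,6,10-trien-4-yl]oxy}dimethylsilane | CC(C)=CCC/C(C)=C/C[C@@H](O[Si](C)(C)C(C)(C)C)/C=C(\C)I | intermediate
28 | B-alkyl-9-borabicyclo[3.3.1]nonane from 18 (boron on the terminal carbon of the former vinyl group) | C1CCC2CCCC1B2CC[C@@]1(C)[C@H](CCCO[Si](C)(C)C(C)(C)C)/C(=C(\C)C(=O)OCC)CC[C@]1(C)O | intermediate (not isolated)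
29 | ethyl (2E)-2-[(2R,3S,4S)-2-{3-[(TBS)oxy]propyl}-3-{(3E,5R,7E)-5-[(TBS)oxy]-3,8,12-trimethyltrideca-3,7,11-trien-1-yl}-4-hydroxy-3,4-dimethylcyclohexylidene]propanoate | CC(C)=CCC/C(C)=C/C[C@@H](O[Si](C)(C)C(C)(C)C)/C=C(\C)CC[C@@]1(C)[C@H](CCCO[Si](C)(C)C(C)(C)C)/C(=C(\C)C(=O)OCC)CC[C@]1(C)O | intermediate
30 | (2E)-2-[(2R,3S,4S)-2-{3-[(TBS)oxy]propyl}-3-{(3E,5R,7E)-5-[(TBS)oxy]-3,8,12-trimethyltrideca-3,7,11-trien-1-yl}-4-hydroxy-3,4-dimethylcyclohexylidene]propan-1-ol | CC(C)=CCC/C(C)=C/C[C@@H](O[Si](C)(C)C(C)(C)C)/C=C(\C)CC[C@@]1(C)[C@H](CCCO[Si](C)(C)C(C)(C)C)/C(=C(\C)CO)CC[C@]1(C)O | intermediate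
31 | (2E)-2-[(2R,3S,4S)-2-{3-[(TBS)oxy]propyl}-3-{(3E,5R,7E)-5-[(TBS)oxy]-3,8,12-trimethyltrideca-3,7,11-trien-1-yl}-4-hydroxy-3,4-dimethylcyclohexylidene]propanal | CC(C)=CCC/C(C)=C/C[C@@H](O[Si](C)(C)C(C)(C)C)/C=C(\C)CC[C@@]1(C)[C@H](CCCO[Si](C)(C)C(C)(C)C)/C(=C(\C)C=O)CC[C@]1(C)O | intermediate
32 | (2E)-2-[(2R,3S,4S)-4-hydroxy-3-[(3E,5R,7E)-5-hydroxy-3,8,12-trimethyltrideca-3,7,11-trien-1-yl]-2-(3-hydroxypropyl)-3,4-dimethylcyclohexylidene]propanal | CC(C)=CCC/C(C)=C/C[C@@H](O)/C=C(\C)CC[C@@]1(C)[C@H](CCCO)/C(=C(\C)C=O)CC[C@]1(C)O | target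

Total step count: 18 (ring part steps 1–9, side-chain part steps 10–14, union and end game steps 15–18).
Longest linear sequence: 13 steps (steps 1–9 and 15–18).

Steps most likely to fail

Step 8. β-Hydride elimination of the palladium homoenolate (giving a vinyl ketone and a reduced alkene) or attack of the cyclopropanolate oxygen on the β-triflyloxy enoate may outrun C–C reductive elimination. The fallback sets out from 12 and returns at 17. α-Methylenation of the methyl ketone (paraformaldehyde, N-methylanilinium trifluoroacetate, THF, reflux) should give the vinyl ketone ethyl (2Z,4S,5S)-4-{3-[(TBS)oxy]propyl}-2,5-dimethyl-5-(prop-2-enoyl)-3-{[(trifluoromethyl)sulfonyl]oxy}hepta-2,6-dienoate F1. Nickel-catalysed reductive conjugate addition of the enol triflate to the enone within the molecule (NiBr2(dme), neocuproine, Mn powder, Et3SiCl, DMF, rt) forms the same C3–C4 bond between the two electrophilic carbons through a silyloxyallylnickel species and should give the triethylsilyl enol ether of 17 F2, which dilute acid on work-up converts to 17.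

Step 2. The controller may discriminate the enolate faces poorly or in the reverse sense, and the B–Br reagent may add across the terminal alkyne. The fallback sets out from 1 and returns at 6; it replaces reagent control by chirality transfer from a carbinol centre.
- Oxidation of 1 (MnO2) gives (E)-3-methylpent-2-en-4-ynal F3, MeMgBr gives racemic (E)-4-methylhex-3-en-5-yn-2-ol F4, and MnO2 gives (E)-4-methylhex-3-en-5-yn-2-one F5.
- Corey–Bakshi–Shibata reduction [(S)-methyl oxazaborolidine, catecholborane, toluene, −78 °C; alkenyl as the large group] should give (R,E)-4-methylhex-3-en-5-yn-2-ol F6.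
- Esterification with 2 (DCC, DMAP) gives (R,E)-4-methylhex-3-en-5-yn-2-yl 5-[(TBS)oxy]pentanoate F7.
- Ireland–Claisen rearrangement (LDA, Me3SiCl, THF, −78 °C → rt; E(O)-enolate, chair with the carbinol methyl equatorial; K2CO3/MeOH in the work-up to take off the alkynyl silyl group) should give (2S,3S,4E)-2-{3-[(TBS)oxy]propyl}-3-ethynyl-3-methylhex-4-enoic acid F8.
- Ozonolysis of the propenyl group (O3, CH2Cl2, −78 °C, then Me2S) gives (2S,3S)-2-{3-[(TBS)oxy]propyl}-3-ethynyl-3-formyl-3-methylpropanoic acid F9, and Wittig methylenation (Ph3P=CH2, THF) returns 6.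

Step 9. Facial selectivity of the methyl addition may be poor or reversed, which would give the C6 epimer. The fallback sets out from 17 and returns at 30; it delivers oxygen instead of carbon to the preferred face.
- Wittig methylenation of the ketone (Ph3P=CH2) gives ethyl (2E)-2-[(2R,3S)-2-{3-[(TBS)oxy]propyl}-3-ethenyl-3-methyl-4-methylidenecyclohexylidene]propanoate F10.
- Epoxidation of the 1,1-disubstituted alkene (mCPBA, NaHCO3, CH2Cl2, 0 °C) gives the spiro-epoxide with oxygen on the face of the C1 methyl F11.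
- LiAlH4 (THF, 0 °C) opens the epoxide at its CH2 and reduces the ester, giving (2E)-2-[(2R,3S,4S)-2-{3-[(TBS)oxy]propyl}-3-ethenyl-4-hydroxy-3,4-dimethylcyclohexylidene]propan-1-ol F12.
- Hydroboration and Suzuki coupling with 27 as in step 15 give 30.

Further compounds
F1 | step 8 | ethyl (2Z,4S,5S)-4-{3-[(TBS)oxy]propyl}-2,5-dimethyl-5-(prop-2-enoyl)-3-{[(trifluoromethyl)sulfonyl]oxy}hepta-2,6-dienoate | C=C[C@@](C(=O)C=C)(C)[C@H](CCCO[Si](C)(C)C(C)(C)C)/C(=C(\C)C(=O)OCC)OS(=O)(=O)C(F)(F)F
F2 | step 8 | triethylsilyl enol ether of 17 | C=C[C@@]1(C)[C@H](CCCO[Si](C)(C)C(C)(C)C)/C(=C(\C)C(=O)OCC)CC=C1O[Si](CC)(CC)CC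
F3 | step 2 | (E)-3-methylpent-2-en-4-ynal | C#C/C(C)=C/C=O
F4 | step 2 | (E)-4-methylhex-3-en-5-yn-2-ol, racemic | C#C/C(C)=C/C(C)O
F5 | step 2 | (E)-4-methylhex-3-en-5-yn-2-one | C#C/C(C)=C/C(C)=O
F6 | step 2 | (R,E)-4-methylhex-3-en-5-yn-2-ol | C#C/C(C)=C/[C@@H](C)O
F7 | step 2 | (R,E)-4-methylhex-3-en-5-yn-2-yl 5-[(TBS)oxy]pentanoate | C#C/C(C)=C/[C@@H](C)OC(=O)CCCCO[Si](C)(C)C(C)(C)C
F8 | step 2 | (2S,3S,4E)-2-{3-[(TBS)oxy]propyl}-3-ethynyl-3-methylhex-4-enoic acid | C/C=C/[C@@](C#C)(C)[C@H](CCCO[Si](C)(C)C(C)(C)C)C(=O)O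
F9 | step 2 | (2S,3S)-2-{3-[(TBS)oxy]propyl}-3-ethynyl-3-formyl-3-methylpropanoic acid | O=C[C@@](C#C)(C)[C@H](CCCO[Si](C)(C)C(C)(C)C)C(=O)O
F10 | step 9 | ethyl (2E)-2-[(2R,3S)-2-{3-[(TBS)oxy]propyl}-3-ethenyl-3-methyl-4-methylidenecyclohexylidene]propanoate | C=C[C@@]1(C)[C@H](CCCO[Si](C)(C)C(C)(C)C)/C(=C(\C)C(=O)OCC)CCC1=C
F11 | step 9 | spiro-epoxide of F10 at the ring methylidene, oxygen cis to the C1 methyl | C=C[C@@]1(C)[C@H](CCCO[Si](C)(C)C(C)(C)C)/C(=C(\C)C(=O)OCC)CC[C@@]12CO2
F12 | step 9 | (2E)-2-[(2R,3S,4S)-2-{3-[(TBS)oxy]propyl}-3-ethenyl-4-hydroxy-3,4-dimethylcyclohexylidene]propan-1-ol | C=C[C@@]1(C)[C@H](CCCO[Si](C)(C)C(C)(C)C)/C(=C(\C)CO)CC[C@]1(C)O
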